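**Plan**

- Cuts: first the bridge CH2–C6 bond at ring A, then the bridge CH2–ring B bond on the ring C side, giving three monomers; ring A is cut at C4–geranyl; ring C is cut at O1–C8a and C8–C(=O) together, then at the side-chain C=C.
- Enabling feature: in ring C the ether oxygen O1 and the butanoyl group sit on neighbouring ring carbons C8a and C8, and C8 is flanked by the C7 oxygen. This is the footprint of a tethered alkoxide and an acyl electrophile added across an aryne C8a≡C8, which the C7 oxygen polarises in the required sense.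
- Forward: fluoroarene, then Z-alkenyl tertiary alcohol, then aryne closure of the pyran ring (O1–C8a) with acylation in the same flask. Bridge 1 (ring C to ring B) and bridge 2 (ring B to ring A) follow by Mannich base / ortho-quinone methide conjugate additions.
- Stereochemistry: the only stereocentre, quaternary C4 of ring A (R), comes from a palladium-catalysed asymmetric allylic dearomatisation. The E alkene comes from geranyl acetate and the Z tether from a Still–Gennari olefination.

Key step: step 6

Remark: ring A is the dearomatised acetyl ring, ring B the central butanoylphloroglucinol, ring C the chromene (O1, C2, C3, C4, C4a, C5 to C8, C8a); enolised triketones are drawn in the tautomer of the given structure; geranyl = (2E)-3,7-dimethylocta-2,6-dien-1-yl.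

**Route**

Step 1
Reactants: 1 1-fluoro-3,5-dimethoxybenzene
Product: 2 2-fluoro-4,6-dimethoxybenzaldehyde
Conditions: POCl3, DMF, 0 to 60 °C; then H2O
Reagents that add atoms: N,N-dimethylformamide CN(C)C=O; water O
Why: Vilsmeier–Haack formylation should go para to one methoxy group and ortho to the other, next to fluorine, as with the chloro and bromo analogues; the minor isomer formylated between the methoxy groups is removed by crystallisation.

Step 2
Reactants: 2 2-fluoro-4,6-dimethoxybenzaldehyde
Product: 3 2-fluoro-4,6-dihydroxybenzaldehyde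
Conditions: BBr3 (3 equiv), CH2Cl2, −78 °C to rt; then H2O
Reagents that add atoms: none
Why: Lewis acid ether cleavage frees both phenols so that acid-labile MOM ethers, which a chromene tolerates at removal, can replace the methyl ethers.

Step 3
Reactants: 3 2-fluoro-4,6-dihydroxybenzaldehyde
Product: 4 2-fluoro-4,6-bis(methoxymethoxy)benzaldehyde
Conditions: NaH (2.5 equiv), MOMCl (2.5 equiv), DMF, 0 °C to rt
Reagents that add atoms: chloromethyl methyl ether COCCl
Why: O-alkylation of the bis-phenoxide; NaH is used because the hydroxyl hydrogen-bonded to the aldehyde reacts slowly with amine bases.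

Step 4
Reactants: 4 2-fluoro-4,6-bis(methoxymethoxy)benzaldehyde
Product: 5 methyl (2Z)-3-[2-fluoro-4,6-bis(methoxymethoxy)phenyl]prop-2-enoate
Conditions: (CF3CH2O)2P(O)CH2CO2Me, KN(SiMe3)2, 18-crown-6, THF, −78 °C
Reagents that add atoms: methyl bis(2,2,2-trifluoroethyl)phosphonoacetate COC(=O)CP(=O)(OCC(F)(F)F)OCC(F)(F)F
Why: Still–Gennari variant of the Horner–Wadsworth–Emmons reaction, whose fast irreversible elimination should give the Z enoate that later holds the alkoxide beside the fluorinated carbon.

Step 5
Reactants: 5 methyl (2Z)-3-[2-fluoro-4,6-bis(methoxymethoxy)phenyl]prop-2-enoate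
Product: 6 (3Z)-4-[2-fluoro-4,6-bis(methoxymethoxy)phenyl]-2-methylbut-3-en-2-ol
Conditions: MeLi (2.3 equiv), THF, −78 to −40 °C; then H2O
Reagents that add atoms: methyllithium [Li]C
Why: double 1,2-addition of methyllithium to the ester gives the tertiary allylic alcohol without touching the Z double bond; at this temperature the fluoroarene ring is not metalated.

Step 6
Reactants: 6 (3Z)-4-[2-fluoro-4,6-bis(methoxymethoxy)phenyl]-2-methylbut-3-en-2-ol
Product: 10 1-[5,7-bis(methoxymethoxy)-2,2-dimethyl-2H-chromen-8-yl]butan-1-one, via dilithio species 7 (not isolated), via aryne 8 (not isolated), via chromenyllithium 9 (not isolated)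
Conditions: n-BuLi (1.0 equiv), THF (0.03 M), −78 °C; s-BuLi (1.1 equiv), −78 °C; warm to 0 °C; recool to −78 °C, PrC(O)N(OMe)Me (1.5 equiv), to 0 °C; then H2O
Reagents that add atoms: N-methoxy-N-methylbutanamide CCCC(=O)N(C)OC
Why: After O-deprotonation, s-BuLi removes the most acidic ring proton, the one between fluorine and a MOM ether, and warming expels LiF to give aryne 8 whose triple bond spans the future C8a and C8. The Z-alkenyl tether holds the lithium alkoxide in the ring plane beside C8a, so it adds to the in-plane π bond in a 6-exo-dig closure that forms the O1–C8a bond and the pyran ring and leaves the carbanion on C8, where the C7 MOM oxygen and O1 chelate lithium. Aryllithium 9 is then acylated by the Weinreb amide, whose stable tetrahedral adduct prevents over-addition, so that the ether oxygen and the butanoyl group enter on neighbouring carbons in one flask. The closest known reaction type is the base-induced benzyne cyclisation of halogenoarenes carrying a tethered alkoxide or amide, with electrophilic capture of the resulting ortho-metalated arene. No stereocentre is formed; the step needs site-selective lithiation (secured at −78 °C by the acidifying fluorine, since a position flanked only by two ethers is metalated slowly) and regioselective addition to the aryne (secured by the tether, which reaches only C8a, and by the C7 oxygen, which directs nucleophiles to the distal aryne carbon).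

Step 7
Reactants: 10 1-[5,7-bis(methoxymethoxy)-2,2-dimethyl-2H-chromen-8-yl]butan-1-one
Product: 11 1-(5,7-dihydroxy-2,2-dimethyl-2H-chromen-8-yl)butan-1-one
Conditions: HCl (1.25 M in MeOH), MeOH, 40 °C
Reagents that add atoms: none
Why: acid-catalysed acetal exchange should remove both MOM groups under conditions that acyl-substituted 2,2-dimethylchromenes tolerate; ketone and ring ether are untouched.

Step 8
Reactants: 11 1-(5,7-dihydroxy-2,2-dimethyl-2H-chromen-8-yl)butan-1-one
Product: 12 1-{6-[(dimethylamino)methyl]-5,7-dihydroxy-2,2-dimethyl-2H-chromen-8-yl}butan-1-one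
Conditions: Eschenmoser's salt (1.05 equiv), CH2Cl2, rt; then aq. NaHCO3
Reagents that add atoms: N,N-dimethylmethyleneiminium iodide C=[N+](C)C.[I-]
Why: Mannich reaction in which the only free ring carbon, C6 between the two hydroxyls, attacks the preformed iminium ion and so receives the future bridge carbon with a leaving group.

Step 9
Reactants: 12 1-{6-[(dimethylamino)methyl]-5,7-dihydroxy-2,2-dimethyl-2H-chromen-8-yl}butan-1-one; 13 1-(2,4,6-trihydroxyphenyl)butan-1-one (4 equiv)
Product: 15 1-{3-[(8-butanoyl-5,7-dihydroxy-2,2-dimethyl-2H-chromen-6-yl)methyl]-2,4,6-trihydroxyphenyl}butan-1-one, via ortho-quinone methide 14 (not isolated)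
Conditions: 1,4-dioxane, 90 °C, argon
Reagents that add atoms: none
Why: on heating, the Mannich base should lose dimethylamine to give ortho-quinone methide 14, which takes up a ring carbon of 13 by conjugate (Michael-type) addition; the excess of symmetrical 13 suppresses double alkylation.

Step 10
Reactants: 15 1-{3-[(8-butanoyl-5,7-dihydroxy-2,2-dimethyl-2H-chromen-6-yl)methyl]-2,4,6-trihydroxyphenyl}butan-1-one
Product: 16 1-{3-[(8-butanoyl-5,7-dihydroxy-2,2-dimethyl-2H-chromen-6-yl)methyl]-5-[(dimethylamino)methyl]-2,4,6-trihydroxyphenyl}butan-1-one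
Conditions: Eschenmoser's salt (1.05 equiv), CH2Cl2, rt; then aq. NaHCO3
Reagents that add atoms: N,N-dimethylmethyleneiminium iodide C=[N+](C)C.[I-]
Why: Mannich reaction at the single unsubstituted carbon of ring B; ring C has no free ring carbon left.

Step 11
Reactants: 17 2-methylbenzene-1,3,5-triol
Product: 18 1-(2,4,6-trihydroxy-3-methylphenyl)ethan-1-one
Conditions: AcCl (1.1 equiv), AlCl3, PhNO2/CH2Cl2, rt to 50 °C; then aq. HCl
Reagents that add atoms: acetyl chloride CC(Cl)=O
Why: Friedel–Crafts acylation of the activated ring should stop after one acyl group because the aluminium-chelated product is deactivated.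

Step 12
Reactants: 18 1-(2,4,6-trihydroxy-3-methylphenyl)ethan-1-one; 19 geranyl acetate
Product: 20 (4R)-2-acetyl-4-[(2E)-3,7-dimethylocta-2,6-dien-1-yl]-3,5-dihydroxy-4-methylcyclohexa-2,5-dien-1-one
Conditions: Pd2(dba)3·CHCl3 (2.5 mol %), (R,R)-DACH-phenyl Trost ligand (7.5 mol %), Et3N (1.1 equiv), CH2Cl2, 0 °C to rt
Reagents that add atoms: none
Why: Tsuji–Trost asymmetric allylic alkylation used as a dearomatisation, in which the methyl-bearing ring carbon (the more electron-rich open carbon, as in the gem-dialkylation of acylphloroglucinols to filicinic acids) attacks the unhindered terminus of the geranyl π-allyl complex of palladium, while the chiral pocket of the ligand selects one face of the planar nucleophile, whose two flanks differ (oxyanion on C4, acetyl-bonded hydroxyl on C2), to set the R quaternary centre.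

Step 13
Reactants: 16 1-{3-[(8-butanoyl-5,7-dihydroxy-2,2-dimethyl-2H-chromen-6-yl)methyl]-5-[(dimethylamino)methyl]-2,4,6-trihydroxyphenyl}butan-1-one; 20 (4R)-2-acetyl-4-[(2E)-3,7-dimethylocta-2,6-dien-1-yl]-3,5-dihydroxy-4-methylcyclohexa-2,5-dien-1-one
Product: 22 (4R)-2-acetyl-6-({3-butanoyl-5-[(8-butanoyl-5,7-dihydroxy-2,2-dimethyl-2H-chromen-6-yl)methyl]-2,4,6-trihydroxyphenyl}methyl)-4-[(2E)-3,7-dimethylocta-2,6-dien-1-yl]-3,5-dihydroxy-4-methylcyclohexa-2,5-dien-1-one, via ortho-quinone methide 21 (not isolated)
Conditions: 1,4-dioxane, 80 °C, argon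
Reagents that add atoms: none
Why: thermal loss of dimethylamine should give ortho-quinone methide 21 on ring B, and the acidic C6 carbon of 20, its only nucleophilic carbon, adds in conjugate fashion to close the second bridge; the quaternary centre is not involved and cannot epimerise.

**Compound list**

1 | 1-fluoro-3,5-dimethoxybenzene | COc1cc(F)cc(OC)c1 | starting material
2 | 2-fluoro-4,6-dimethoxybenzaldehyde | COc1cc(F)c(C=O)c(OC)c1 | intermediate
3 | 2-fluoro-4,6-dihydroxybenzaldehyde | Oc1cc(F)c(C=O)c(O)c1 | intermediate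
4 | 2-fluoro-4,6-bis(methoxymethoxy)benzaldehyde | COCOc1cc(F)c(C=O)c(OCOC)c1 | intermediate
5 | methyl (2Z)-3-[2-fluoro-4,6-bis(methoxymethoxy)phenyl]prop-2-enoate | COCOc1cc(F)c(/C=C\C(=O)OC)c(OCOC)c1 | intermediate
6 | (3Z)-4-[2-fluoro-4,6-bis(methoxymethoxy)phenyl]-2-methylbut-3-en-2-ol | COCOc1cc(F)c(/C=C\C(C)(C)O)c(OCOC)c1 | intermediate
7 | dilithio species: lithium alkoxide of 6 lithiated on the ring carbon between fluorine and the neighbouring MOM ether | COCOc1cc(OCOC)c(/C=C\C(C)(C)O[Li])c(F)c1[Li] | intermediate
8 | aryne: lithium alkoxide of 6 with a ring triple bond in place of C–F and the neighbouring C–H | COCOC1=CC(OCOC)=C(/C=C\C(C)(C)O[Li])C#C1 | intermediate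
9 | [5,7-bis(methoxymethoxy)-2,2-dimethyl-2H-chromen-8-yl]lithium | COCOc1cc(OCOC)c2C=CC(C)(C)Oc2c1[Li] | intermediate
10 | 1-[5,7-bis(methoxymethoxy)-2,2-dimethyl-2H-chromen-8-yl]butan-1-one | CCCC(=O)c1c(OCOC)cc(OCOC)c2C=CC(C)(C)Oc12 | intermediate
11 | 1-(5,7-dihydroxy-2,2-dimethyl-2H-chromen-8-yl)butan-1-one | CCCC(=O)c1c(O)cc(O)c2C=CC(C)(C)Oc12 | intermediate
12 | 1-{6-[(dimethylamino)methyl]-5,7-dihydroxy-2,2-dimethyl-2H-chromen-8-yl}butan-1-one | CCCC(=O)c1c(O)c(CN(C)C)c(O)c2C=CC(C)(C)Oc12 | intermediate
13 | 1-(2,4,6-trihydroxyphenyl)butan-1-one | CCCC(=O)c1c(O)cc(O)cc1O | starting material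
14 | ortho-quinone methide of 12: 8-butanoyl-5-hydroxy-2,2-dimethyl-6-methylidene-2H-chromen-7(6H)-one | CCCC(=O)C1=C2OC(C)(C)C=CC2=C(O)C(=C)C1=O | intermediate
15 | 1-{3-[(8-butanoyl-5,7-dihydroxy-2,2-dimethyl-2H-chromen-6-yl)methyl]-2,4,6-trihydroxyphenyl}butan-1-one | CCCC(=O)c1c(O)cc(O)c(Cc2c(O)c3C=CC(C)(C)Oc3c(C(=O)CCC)c2O)c1O | intermediate
16 | 1-{3-[(8-butanoyl-5,7-dihydroxy-2,2-dimethyl-2H-chromen-6-yl)methyl]-5-[(dimethylamino)methyl]-2,4,6-trihydroxyphenyl}butan-1-one | CCCC(=O)c1c(O)c(CN(C)C)c(O)c(Cc2c(O)c3C=CC(C)(C)Oc3c(C(=O)CCC)c2O)c1O | intermediate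
17 | 2-methylbenzene-1,3,5-triol | Cc1c(O)cc(O)cc1O | starting material
18 | 1-(2,4,6-trihydroxy-3-methylphenyl)ethan-1-one | CC(=O)c1c(O)cc(O)c(C)c1O | intermediate
19 | geranyl acetate, (2E)-3,7-dimethylocta-2,6-dien-1-yl acetate | CC(=O)OC/C=C(\C)CCC=C(C)C | starting material
20 | (4R)-2-acetyl-4-[(2E)-3,7-dimethylocta-2,6-dien-1-yl]-3,5-dihydroxy-4-methylcyclohexa-2,5-dien-1-one | O=C1C=C(O)[C@@](C)(C/C=C(\C)CCC=C(C)C)C(O)=C1C(C)=O | intermediate
21 | ortho-quinone methide of 16: ring B as 6-methylidenecyclohexa-2,4-dienone, ring C unchanged | CCCC(=O)C1=C(O)C(Cc2c(O)c3C=CC(C)(C)Oc3c(C(=O)CCC)c2O)=C(O)C(=C)C1=O | intermediate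
22 | (4R)-2-acetyl-6-({3-butanoyl-5-[(8-butanoyl-5,7-dihydroxy-2,2-dimethyl-2H-chromen-6-yl)methyl]-2,4,6-trihydroxyphenyl}methyl)-4-[(2E)-3,7-dimethylocta-2,6-dien-1-yl]-3,5-dihydroxy-4-methylcyclohexa-2,5-dien-1-one | CCCC(=O)c1c(O)c(CC2=C(O)[C@@](C)(C/C=C(\C)CCC=C(C)C)C(O)=C(C(C)=O)C2=O)c(O)c(Cc2c(O)c3c(c(C(=O)CCC)c2O)OC(C)(C)C=C3)c1O | target

**Step count and risks**

Total step count: 13. Longest linear sequence: 11 steps (steps 1 to 10, then step 13).

Steps most likely to fail:

Step 12. The chiral catalyst may discriminate poorly between the faces of a nucleophile whose two flanks differ only in charge and hydrogen bonding. Alkylation may also go to the unsubstituted ring carbon or to oxygen, and the geranyl π-allyl complex may lose its E geometry. The antipodal ligand is equally available should the facial sense turn out reversed. Fallback, from 18 back to 20: base-mediated dearomatising alkylation with geranyl bromide (NaOMe, MeOH, 0 °C), an SN2 process that keeps the E alkene, should give racemic 2-acetyl-4-geranyl-3,5-dihydroxy-4-methylcyclohexa-2,5-dien-1-one F2. The strongly acidic dearomatised product is extracted into aqueous NaHCO3 away from aromatic isomers. Preparative chromatography on cellulose tris(3,5-dimethylphenylcarbamate) then separates 20 from its enantiomer, (4S)-2-acetyl-4-geranyl-3,5-dihydroxy-4-methylcyclohexa-2,5-dien-1-one F3.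

Step 6. Lithiation may go to the position between the two MOM ethers, s-BuLi may add to the styrenyl double bond, the aryne may be captured intermolecularly before ring closure, or the aryllithium may be protonated before acylation. Fallback, from 6 back to 10: after the same double deprotonation at −78 °C, the ortho-fluoroaryllithium is acylated with N-methoxy-N-methylbutanamide at −78 °C before any fluoride is lost. This should give (Z)-1-[2-fluoro-3-(3-hydroxy-3-methylbut-1-en-1-yl)-4,6-bis(methoxymethoxy)phenyl]butan-1-one F1. K2CO3 in DMF at 60 °C then closes the same O1–C8a bond by intramolecular nucleophilic aromatic substitution of the fluoride, now activated by the ortho carbonyl group.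

Step 13. Retro-Mannich methylene transfer, cleavage of the existing bridge under warm basic conditions and homodimer formation may scramble the three units. Fallback, from 20 and 15 back to 22, with the roles reversed: 20 with Eschenmoser's salt at 0 °C should give the Mannich base (4R)-2-acetyl-6-[(dimethylamino)methyl]-4-geranyl-3,5-dihydroxy-4-methylcyclohexa-2,5-dien-1-one F4. On gentle warming with 15 and NaOAc in MeCN at 40 °C it loses dimethylamine to give the 2-methylidene trione with the quaternary centre unchanged, F5, not isolated. F5 forms at lower temperature than an aromatic ortho-quinone methide and is trapped by the single free carbon of ring B.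

**Further compounds**

F1 | step 6 | (Z)-1-[2-fluoro-3-(3-hydroxy-3-methylbut-1-en-1-yl)-4,6-bis(methoxymethoxy)phenyl]butan-1-one | CCCC(=O)c1c(F)c(/C=C\C(C)(C)O)c(OCOC)cc1OCOC
F2 | step 12 | racemic 2-acetyl-4-geranyl-3,5-dihydroxy-4-methylcyclohexa-2,5-dien-1-one | CC(=O)C1=C(O)C(C)(C/C=C(\C)CCC=C(C)C)C(O)=CC1=O
F3 | step 12 | (4S)-2-acetyl-4-geranyl-3,5-dihydroxy-4-methylcyclohexa-2,5-dien-1-one | O=C1C=C(O)[C@](C)(C/C=C(\C)CCC=C(C)C)C(O)=C1C(C)=O
F4 | step 13 | (4R)-2-acetyl-6-[(dimethylamino)methyl]-4-geranyl-3,5-dihydroxy-4-methylcyclohexa-2,5-dien-1-one | O=C1C(CN(C)C)=C(O)[C@@](C)(C/C=C(\C)CCC=C(C)C)C(O)=C1C(C)=O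
F5 | step 13 | 4-acetyl-6-geranyl-5-hydroxy-6-methyl-2-methylidenecyclohex-4-ene-1,3-dione, quaternary centre as in 20 | O=C1C(=C)C(=O)[C@@](C)(C/C=C(\C)CCC=C(C)C)C(O)=C1C(C)=O
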